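**Plan**

Numbering (labdane): decalin C1–C10 (ring A = C1–C5 and C10, ring B = C5–C10), side-chain alkene C11=C12, butenolide C13–C16, C17 = exocyclic CH2 on C8, C18/C19 = CH3/CH2OAc on C4, C20 = CH3 on C10; TBS = tert-butyldimethylsilyl.
Retrosynthetic cuts, in order: acetyl–O19; C12–C13 (Stille); C11=C12 (Takai); C8=C17 (methylenation of a C8 ketone); then C5–C10 and C8–C9 together (intramolecular Diels–Alder); C6=C7 (Wittig) and C3–C4 (iridium-catalysed tert-(hydroxy)prenylation), back to geranyl acetate and isoprene oxide.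
Forward: the open chain is joined first (C3–C4, then C6–C8 as a silyl dienol ether, then the C9=C10–C11 enal); rings A and B close together in step 10 (ring B by the cycloaddition, ring A through the C1–C4 tether); the butenolide ring is attached intact at the end.
Enabling feature: the trans C5–C10 fusion with the angular C20 methyl, the C9 stereocentre carrying the one-carbon arm C11, and C8, which is sp2 in the target and can be carried as a silyloxy carbon, make ring B a cyclohexene from the diene C5=C6–C7=C8 and the (E)-enal C9=C10, with C1–C4 as the tether.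
Stereochemistry: C3 and C4 from the chiral iridium catalyst (anti diol); C5, C9 and C10 from the cycloaddition (enal geometry, endo aldehyde with anti tether, equatorial C3 silyloxy group in a chair-like tether); C9=C10 (E) from geranyl acetate, C11=C12 (E) from the Takai reaction.

Key step: step 10

Assumption 1: (S)-Tol-BINAP is taken as the ligand antipode that gives the 6R,7R diol 5; if the first run shows the opposite sense, (R)-Tol-BINAP is used and nothing else changes.
Assumption 2: 3-bromofuran-2(5H)-one (21) is bought; otherwise it is made in one pot from furan-2(5H)-one (Br2, then Et3N).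

**Route**

Step 1
Reactants: 1 geranyl acetate
Product: 3 (2E)-3-methyl-6-oxohex-2-en-1-yl acetate, via secondary ozonide 2 (not isolated)
Conditions: O3 (1.0 equiv, Sudan Red 7B end point), CH2Cl2, −78 °C; then PPh3, −78 °C → rt
Reagents that add atoms: ozone, [O-][O+]=O
Why: Chemoselective ozonolysis with reductive work-up: the electron-rich isopropylidene alkene reacts much faster than the C2=C3 alkene, which is deactivated by the allylic acetate, so the (E)-trisubstituted alkene (later C9=C10) should survive.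

Step 2
Reactants: 3 (2E)-3-methyl-6-oxohex-2-en-1-yl acetate; 4 2-methyl-2-vinyloxirane (racemic isoprene monoxide)
Product: 5 (2E,6R,7R)-6-hydroxy-7-(hydroxymethyl)-3,7-dimethylnona-2,8-dien-1-yl acetate
Conditions: Ir catalyst preformed from [Ir(cod)Cl]2, (S)-Tol-BINAP, 4-cyano-3-nitrobenzoic acid and allyl acetate (5 mol%), K3PO4 (5 mol%), i-PrOH (2 equiv), 4 (3 equiv), THF, 45 °C
Reagents that add atoms: none
Why: Iridium-catalysed transfer-hydrogenative tert-(hydroxy)prenylation of an aldehyde: the (E)-σ-allyliridium formed by ionisation of the vinyl epoxide adds through a closed chair transition state, which gives the anti diol (C3–OH and C19 cis on the later ring A) and the C4 quaternary centre, the ligand fixing C3 as R, while the trisubstituted allylic acetate is too poor a π-ligand to be ionised.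

Step 3
Reactants: 5 (2E,6R,7R)-6-hydroxy-7-(hydroxymethyl)-3,7-dimethylnona-2,8-dien-1-yl acetate
Product: 6 (2E,6R,7R)-6-(TBS-oxy)-7-[(TBS-oxy)methyl]-3,7-dimethylnona-2,8-dien-1-yl acetate
Conditions: TBSOTf (2.4 equiv), 2,6-lutidine, CH2Cl2, −78 → 0 °C
Reagents that add atoms: tert-butyldimethylsilyl triflate, CC(C)(C)[Si](C)(C)OS(=O)(=O)C(F)(F)F
Why: Silylation with a silyl triflate protects the neopentyl primary and the hindered secondary hydroxyl as open-chain ethers; a cyclic acetal is avoided on purpose, because a cis-fused dioxane would have to leave its chair (C2 axial next to O3) in the cycloaddition transition state that leads to the natural C4/C10 relationship.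

Step 4
Reactants: 6 (2E,6R,7R)-6-(TBS-oxy)-7-[(TBS-oxy)methyl]-3,7-dimethylnona-2,8-dien-1-yl acetate
Product: 8 (2E,6R,7R)-6-(TBS-oxy)-7-[(TBS-oxy)methyl]-9-hydroxy-3,7-dimethylnon-2-en-1-yl acetate, via B-alkyl-9-BBN adduct 7 (not isolated)
Conditions: 9-BBN (1.5 equiv), THF, 0 → 40 °C; then 30% H2O2, 3 M aq. NaOAc, 0 °C → rt
Reagents that add atoms: hydrogen peroxide, OO
Why: Anti-Markovnikov hydroboration–oxidation: 9-BBN adds to the monosubstituted vinyl group far faster than to the trisubstituted alkene and puts boron on the terminal carbon (C6), and the acetate-buffered oxidation should leave the allylic acetate intact.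

Step 5
Reactants: 8 (2E,6R,7R)-6-(TBS-oxy)-7-[(TBS-oxy)methyl]-9-hydroxy-3,7-dimethylnon-2-en-1-yl acetate
Product: 9 (2E,6R,7R)-6-(TBS-oxy)-7-[(TBS-oxy)methyl]-3,7-dimethyl-9-oxonon-2-en-1-yl acetate
Conditions: Dess–Martin periodinane (1.3 equiv), pyridine, CH2Cl2, 0 °C → rt
Reagents that add atoms: none
Why: Dess–Martin oxidation of a primary alcohol to the aldehyde under buffered conditions; the α-carbon is a CH2 next to the quaternary C4, so nothing can epimerise.

Step 6
Reactants: 9 (2E,6R,7R)-6-(TBS-oxy)-7-[(TBS-oxy)methyl]-3,7-dimethyl-9-oxonon-2-en-1-yl acetate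
Product: 10 (2E,6R,7R,9E)-6-(TBS-oxy)-7-[(TBS-oxy)methyl]-3,7-dimethyl-11-oxoundeca-2,9-dien-1-yl acetate
Conditions: Ph3P=CHCHO (1.5 equiv), toluene, 80 °C
Reagents that add atoms: (triphenylphosphoranylidene)acetaldehyde, O=CC=P(c1ccccc1)(c1ccccc1)c1ccccc1
Why: Wittig olefination with the stabilised formylmethylene ylide adds C7 and C8 in one step and should give the (E)-enal, the aliphatic aldehyde reacting faster than the enal product.

Step 7
Reactants: 10 (2E,6R,7R,9E)-6-(TBS-oxy)-7-[(TBS-oxy)methyl]-3,7-dimethyl-11-oxoundeca-2,9-dien-1-yl acetate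
Product: 11 (2E,6R,7R,8E,10E)-6,11-bis(TBS-oxy)-7-[(TBS-oxy)methyl]-3,7-dimethylundeca-2,8,10-trien-1-yl acetate
Conditions: TBSOTf (1.3 equiv), Et3N (3 equiv), CH2Cl2, −78 → 0 °C
Reagents that add atoms: tert-butyldimethylsilyl triflate, CC(C)(C)[Si](C)(C)OS(=O)(=O)C(F)(F)F
Why: Soft enolisation to a silyl dienol ether (O-silylation of the enal, then γ-deprotonation by Et3N): C5 is the only γ-position with hydrogen, the s-trans enal gives the (E)-enol ether and the quaternary C4 should force the new C5=C6 bond E.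

Step 8
Reactants: 11 (2E,6R,7R,8E,10E)-6,11-bis(TBS-oxy)-7-[(TBS-oxy)methyl]-3,7-dimethylundeca-2,8,10-trien-1-yl acetate
Product: 12 (2E,6R,7R,8E,10E)-6,11-bis(TBS-oxy)-7-[(TBS-oxy)methyl]-3,7-dimethylundeca-2,8,10-trien-1-ol
Conditions: i-Bu2AlH (2.5 equiv), CH2Cl2, −78 °C; aq. potassium sodium tartrate (KNaC4H4O6)
Reagents that add atoms: none
Why: Reductive cleavage of the acetate with i-Bu2AlH at −78 °C frees the allylic alcohol without touching the silyl ethers or the silyl dienol ether, which would not survive methanolysis or fluoride.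

Step 9
Reactants: 12 (2E,6R,7R,8E,10E)-6,11-bis(TBS-oxy)-7-[(TBS-oxy)methyl]-3,7-dimethylundeca-2,8,10-trien-1-ol
Product: 13 (2E,6R,7R,8E,10E)-6,11-bis(TBS-oxy)-7-[(TBS-oxy)methyl]-3,7-dimethylundeca-2,8,10-trienal
Conditions: MnO2 (20 equiv), CH2Cl2, rt
Reagents that add atoms: none
Why: Allylic oxidation with MnO2 is neutral, stops at the aldehyde, keeps the E geometry of C9=C10 and should leave the electron-rich dienol ether alone.

Step 10
Reactants: 13 (2E,6R,7R,8E,10E)-6,11-bis(TBS-oxy)-7-[(TBS-oxy)methyl]-3,7-dimethylundeca-2,8,10-trienal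
Product: 14 (1S,2R,4aS,5R,6R,8aR)-2,6-bis(TBS-oxy)-5-[(TBS-oxy)methyl]-5,8a-dimethyl-1,2,4a,5,6,7,8,8a-octahydronaphthalene-1-carbaldehyde (labdane numbering: 3R,4R,5S,8R,9S,10R; Δ6; C11 = CHO)
Conditions: Me2AlCl (1.1 equiv), CH2Cl2, −78 → −40 °C; Et3N, then aq. NaHCO3
Reagents that add atoms: none
Why: Me2AlCl binds the aldehyde oxygen and the (E)-enal C9=C10 adds suprafacially across the silyloxydiene C5=C6–C7=C8 in a concerted, asynchronous [4+2] cycloaddition, the closest known reaction type being the Lewis-acid-promoted intramolecular Diels–Alder reaction of 1,7,9-decatrienals; the silyloxy-bearing C8 bonds to the α-carbon C9 and C5 to the β-carbon C10, which is the electronically matched orientation. Ring B closes as the cyclohexene of the cycloaddition (bonds C5–C10 and C8–C9), and ring A closes at the same time as the six-membered ring spanned by the C1–C4 tether through the C5–C10 bond. C9 and C10 follow from the enal geometry (formyl and methyl cis), C5 from the transition state with the aldehyde endo and the tether anti, which gives the trans ring fusion, and C8 from the (E)-enol ether (silyloxy cis to formyl; this centre is removed later). The absolute sense of the three lasting centres is set by C3 and C4: in the chair-like tether the C3 silyloxy group lies equatorial, which places the C19 arm axial and syn to the developing C20 methyl, whereas attack on the other diene face needs an axial silyloxy group. The step needs endo/anti-tether selectivity and this diene-face selectivity; the first is raised by Lewis-acid coordination of the enal, the second rests on a modest conformational bias that is amplified by running at −78 °C, which is why the diol is kept as open-chain silyl ethers and the enal is activated instead of heated. Me2AlCl also scavenges adventitious protons, which protects the silyl dienol ether.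

Step 11
Reactants: 14 cycloadduct (octalin carbaldehyde)
Product: 15 (1S,2R,4aS,5R,6R,8aR)-2,6-bis(TBS-oxy)-5-[(TBS-oxy)methyl]-5,8a-dimethyldecahydronaphthalene-1-carbaldehyde (labdane numbering: 3R,4R,5S,8R,9S,10R)
Conditions: H2 (1 atm), Pd/C (5 wt%), EtOAc, rt
Reagents that add atoms: none
Why: Heterogeneous catalytic hydrogenation saturates the cis-disubstituted C6=C7 bond, the only alkene present, while the hindered aliphatic aldehyde and the silyl ethers should be inert under these conditions.

Step 12
Reactants: 15 saturated decalin carbaldehyde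
Product: 16 (E)-vinyl iodide: 15 with the C9 formyl group turned into (E)-CH=CHI (C11=C12); 3,8,19-tris(TBS-oxy); 3R,4R,5S,8R,9S,10R
Conditions: CrCl2 (8 equiv), CHI3 (3 equiv), THF–1,4-dioxane (1:6), 0 °C → rt
Reagents that add atoms: iodoform, IC(I)I
Why: Takai iodo-olefination: the gem-dichromium reagent from CHI3 and CrCl2 adds to the aldehyde and eliminates to the (E)-vinyl iodide under non-basic conditions that should neither epimerise C9 nor eliminate the β-silyloxy group.

Step 13
Reactants: 16 tris-silylated (E)-vinyl iodide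
Product: 17 triol: (3R,4R,5S,8R,9S,10R)-3,8,19-trihydroxy decalin with (E)-CH=CHI on C9
Conditions: HF·pyridine, pyridine, THF, 0 °C → rt
Reagents that add atoms: none
Why: Fluoride-mediated desilylation with buffered HF·pyridine removes all three silyl ethers without base, so the vinyl iodide is not dehydrohalogenated.

Step 14
Reactants: 17 triol
Product: 18 3,19-acetonide with free C8 hydroxyl; (3R,4R,5S,8R,9S,10R); (E)-CH=CHI on C9
Conditions: Me2C(OMe)2, PPTS (cat.), CH2Cl2, rt
Reagents that add atoms: 2,2-dimethoxypropane, COC(C)(C)OC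
Why: Acetalisation (transketalisation) ties the cis 3,19-diol into a six-membered acetonide, which the now rigid trans-decalin tolerates, and leaves the isolated, hindered axial C8 hydroxyl free.

Step 15
Reactants: 18 acetonide alcohol
Product: 19 C8 ketone: (3R,4R,5S,9S,10R)-3,19-acetonide, 8-oxo, (E)-CH=CHI on C9
Conditions: Dess–Martin periodinane (1.5 equiv), pyridine, CH2Cl2, 0 °C → rt
Reagents that add atoms: none
Why: Dess–Martin oxidation of the secondary alcohol to the ketone under buffered, non-enolising conditions, so that the allylic C9–H next to the new carbonyl stays in place.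

Step 16
Reactants: 19 C8 ketone
Product: 20 exocyclic alkene: (3R,4R,5S,9R,10R)-3,19-acetonide, C8=C17H2, (E)-CH=CHI on C9
Conditions: Cp2TiMe2 (3 equiv), toluene–THF, 65 °C, dark
Reagents that add atoms: dimethyltitanocene, C[Ti](C)(C1C=CC=C1)C1C=CC=C1
Why: Petasis methylenation: the titanium methylidene formed thermally from Cp2TiMe2 is not basic, so the ketone with its enolisable, allylic C9–H should be methylenated without epimerisation or double-bond migration.

Step 17
Reactants: 21 3-bromofuran-2(5H)-one
Product: 22 3-(tributylstannyl)furan-2(5H)-one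
Conditions: (Bu3Sn)2 (1.3 equiv), Pd(PPh3)4 (5 mol%), toluene, 100 °C
Reagents that add atoms: hexabutylditin, CCCC[Sn](CCCC)(CCCC)[Sn](CCCC)(CCCC)CCCC
Why: Palladium-catalysed stannylation of a vinyl bromide with a distannane (oxidative addition, Sn–Sn transmetalation, reductive elimination) gives the 3-metallated butenolide.

Step 18
Reactants: 20 exocyclic alkene vinyl iodide; 22 3-(tributylstannyl)furan-2(5H)-one
Product: 23 3,19-O-isopropylidene-14-deoxy-11,12-didehydroandrographolide; (3R,4R,5S,9R,10R), 11E
Conditions: Pd(PPh3)4 (10 mol%), CuI (20 mol%), DMF, 45 °C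
Reagents that add atoms: none
Why: Stille coupling with copper co-catalysis joins C12 to C13 with retention of the E geometry under neutral conditions that the butenolide and the exocyclic alkene should tolerate.

Step 19
Reactants: 23 acetonide-protected dienyl butenolide
Product: 24 14-deoxy-11,12-didehydroandrographolide (3,19-diol); (3R,4R,5S,9R,10R), 11E
Conditions: AcOH–H2O (4:1), rt
Reagents that add atoms: none
Why: Acid-catalysed acetal hydrolysis with aqueous acetic acid is mild enough to leave the exocyclic methylene and the dienyl butenolide unchanged.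

Step 20
Reactants: 24 3,19-diol
Product: 25 target, 19-O-acetyl-14-deoxy-11,12-didehydroandrographolide (CNP0346413.1)
Conditions: Ac2O (1.1 equiv), pyridine, CH2Cl2, −20 → 0 °C
Reagents that add atoms: acetic anhydride, CC(=O)OC(C)=O
Why: Selective acylation: the primary C19 hydroxyl should react much faster with acetic anhydride at low temperature than the secondary C3 hydroxyl next to the quaternary C4.

**Compound list**

1 | geranyl acetate | CC(C)=CCC/C(C)=C/COC(C)=O | starting material
2 | (2E)-5-(5,5-dimethyl-1,2,4-trioxolan-3-yl)-3-methylpent-2-en-1-yl acetate, secondary ozonide (not isolated) | CC1(C)OOC(CC/C(C)=C/COC(C)=O)O1 | intermediate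
3 | (2E)-3-methyl-6-oxohex-2-en-1-yl acetate | O=CCC/C(C)=C/COC(C)=O | intermediate
4 | 2-methyl-2-vinyloxirane (racemic) | CC1(C=C)CO1 | starting material
5 | (2E,6R,7R)-6-hydroxy-7-(hydroxymethyl)-3,7-dimethylnona-2,8-dien-1-yl acetate | C=C[C@](C)(CO)[C@H](O)CC/C(C)=C/COC(C)=O | intermediate
6 | (2E,6R,7R)-6-(TBS-oxy)-7-[(TBS-oxy)methyl]-3,7-dimethylnona-2,8-dien-1-yl acetate | C=C[C@](C)(CO[Si](C)(C)C(C)(C)C)[C@H](O[Si](C)(C)C(C)(C)C)CC/C(C)=C/COC(C)=O | intermediate
7 | B-alkyl-9-BBN adduct of 6, boron on the terminal carbon (not isolated) | B1(CC[C@](C)(CO[Si](C)(C)C(C)(C)C)[C@H](O[Si](C)(C)C(C)(C)C)CC/C(C)=C/COC(C)=O)C2CCCC1CCC2 | intermediate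
8 | (2E,6R,7R)-6-(TBS-oxy)-7-[(TBS-oxy)methyl]-9-hydroxy-3,7-dimethylnon-2-en-1-yl acetate | OCC[C@](C)(CO[Si](C)(C)C(C)(C)C)[C@H](O[Si](C)(C)C(C)(C)C)CC/C(C)=C/COC(C)=O | intermediate
9 | (2E,6R,7R)-6-(TBS-oxy)-7-[(TBS-oxy)methyl]-3,7-dimethyl-9-oxonon-2-en-1-yl acetate | O=CC[C@](C)(CO[Si](C)(C)C(C)(C)C)[C@H](O[Si](C)(C)C(C)(C)C)CC/C(C)=C/COC(C)=O | intermediate
10 | (2E,6R,7R,9E)-6-(TBS-oxy)-7-[(TBS-oxy)methyl]-3,7-dimethyl-11-oxoundeca-2,9-dien-1-yl acetate | O=C/C=C/C[C@](C)(CO[Si](C)(C)C(C)(C)C)[C@H](O[Si](C)(C)C(C)(C)C)CC/C(C)=C/COC(C)=O | intermediate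
11 | (2E,6R,7R,8E,10E)-6,11-bis(TBS-oxy)-7-[(TBS-oxy)methyl]-3,7-dimethylundeca-2,8,10-trien-1-yl acetate | CC(C)(C)[Si](C)(C)O/C=C/C=C/[C@](C)(CO[Si](C)(C)C(C)(C)C)[C@H](O[Si](C)(C)C(C)(C)C)CC/C(C)=C/COC(C)=O | intermediate
12 | (2E,6R,7R,8E,10E)-6,11-bis(TBS-oxy)-7-[(TBS-oxy)methyl]-3,7-dimethylundeca-2,8,10-trien-1-ol | CC(C)(C)[Si](C)(C)O/C=C/C=C/[C@](C)(CO[Si](C)(C)C(C)(C)C)[C@H](O[Si](C)(C)C(C)(C)C)CC/C(C)=C/CO | intermediate
13 | (2E,6R,7R,8E,10E)-6,11-bis(TBS-oxy)-7-[(TBS-oxy)methyl]-3,7-dimethylundeca-2,8,10-trienal (cycloaddition precursor) | CC(C)(C)[Si](C)(C)O/C=C/C=C/[C@](C)(CO[Si](C)(C)C(C)(C)C)[C@H](O[Si](C)(C)C(C)(C)C)CC/C(C)=C/C=O | intermediate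
14 | (1S,2R,4aS,5R,6R,8aR)-2,6-bis(TBS-oxy)-5-[(TBS-oxy)methyl]-5,8a-dimethyl-1,2,4a,5,6,7,8,8a-octahydronaphthalene-1-carbaldehyde (cycloadduct) | CC(C)(C)[Si](C)(C)O[C@@H]1C=C[C@@H]2[C@](C)(CO[Si](C)(C)C(C)(C)C)[C@H](O[Si](C)(C)C(C)(C)C)CC[C@@]2(C)[C@@H]1C=O | intermediate
15 | (1S,2R,4aS,5R,6R,8aR)-2,6-bis(TBS-oxy)-5-[(TBS-oxy)methyl]-5,8a-dimethyldecahydronaphthalene-1-carbaldehyde | CC(C)(C)[Si](C)(C)O[C@@H]1CC[C@@H]2[C@](C)(CO[Si](C)(C)C(C)(C)C)[C@H](O[Si](C)(C)C(C)(C)C)CC[C@@]2(C)[C@@H]1C=O | intermediate
16 | 3,8,19-tris(TBS-oxy) trans-decalin with (E)-2-iodovinyl on C9; 3R,4R,5S,8R,9S,10R | CC(C)(C)[Si](C)(C)O[C@@H]1CC[C@@H]2[C@](C)(CO[Si](C)(C)C(C)(C)C)[C@H](O[Si](C)(C)C(C)(C)C)CC[C@@]2(C)[C@@H]1/C=C/I | intermediate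
17 | 3,8,19-triol with (E)-2-iodovinyl on C9; 3R,4R,5S,8R,9S,10R | O[C@@H]1CC[C@@H]2[C@](C)(CO)[C@H](O)CC[C@@]2(C)[C@@H]1/C=C/I | intermediate
18 | 3,19-acetonide, 8-hydroxy (axial), (E)-2-iodovinyl on C9; 3R,4R,5S,8R,9S,10R | O[C@@H]1CC[C@@H]2[C@]3(C)COC(C)(C)O[C@@H]3CC[C@@]2(C)[C@@H]1/C=C/I | intermediate
19 | 3,19-acetonide, 8-oxo, (E)-2-iodovinyl on C9; 3R,4R,5S,9S,10R | O=C1CC[C@@H]2[C@]3(C)COC(C)(C)O[C@@H]3CC[C@@]2(C)[C@@H]1/C=C/I | intermediate
20 | 3,19-acetonide, 8(17)-methylene, (E)-2-iodovinyl on C9; 3R,4R,5S,9R,10R | C=C1CC[C@@H]2[C@]3(C)COC(C)(C)O[C@@H]3CC[C@@]2(C)[C@@H]1/C=C/I | intermediate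
21 | 3-bromofuran-2(5H)-one | O=C1OCC=C1Br | starting material
22 | 3-(tributylstannyl)furan-2(5H)-one | CCCC[Sn](CCCC)(CCCC)C1=CCOC1=O | intermediate
23 | 3,19-O-isopropylidene-14-deoxy-11,12-didehydroandrographolide; 3R,4R,5S,9R,10R, 11E | C=C1CC[C@@H]2[C@]3(C)COC(C)(C)O[C@@H]3CC[C@@]2(C)[C@@H]1/C=C/C1=CCOC1=O | intermediate
24 | 14-deoxy-11,12-didehydroandrographolide; 3R,4R,5S,9R,10R, 11E | C=C1CC[C@@H]2[C@](C)(CO)[C@H](O)CC[C@@]2(C)[C@@H]1/C=C/C1=CCOC1=O | intermediate
25 | 19-O-acetyl-14-deoxy-11,12-didehydroandrographolide (CNP0346413.1); 3R,4R,5S,9R,10R, 11E | C=C1CC[C@@H]2[C@](C)(COC(C)=O)[C@H](O)CC[C@@]2(C)[C@@H]1/C=C/C1=CCOC1=O | target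

**Step count and risks**

Total step count: 20. Longest linear sequence: 19 steps (steps 1–16 and 18–20); step 17 prepares the stannane 22 separately.

Steps most likely to fail:

1. Step 10 (cycloaddition). The transition state on the other diene face (axial C3 silyloxy group) or the exo, cis-fused mode may compete, because the substrate bias is only conformational. The silyl dienol ether may also react ionically with the activated enal (Michael addition without ring closure, or desilylation). Fallback: reagent control in place of substrate control. Setting out from 13 and coming back at 14, the cycloaddition is run with a chiral cationic oxazaborolidine Lewis acid (proline-derived B-o-tolyl oxazaborolidine activated by triflimide, 20 mol%, CH2Cl2, −78 °C). The catalyst antipode is chosen so that its facial preference for the enal reinforces the substrate preference; this is a known way to catalyse Diels–Alder reactions of enals with silyloxydienes. This fallback makes no new compound (F0).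

2. Step 16 (methylenation). Carbonyl addition at the hindered C8 ketone may be slow, so that enolisation toward C9 takes over, with epimerisation or migration of the side-chain double bond into conjugation. Fallback: a two-stage Peterson olefination. Setting out from 19, the non-basic organocerium reagent from Me3SiCH2Li and CeCl3 (THF, −78 °C) adds to the ketone and gives the β-hydroxysilane F1 (hydroxyl expected axial; either C8 epimer serves). Syn-elimination of its potassium alkoxide (KH, THF, 0 °C → rt) then gives the exocyclic alkene and the route is rejoined at 20.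

3. Step 12 (Takai reaction). Addition of the bulky gem-dichromium reagent to the aldehyde, which is flanked by the quaternary C10 and the axial C8 silyloxy group, may be sluggish, allowing reduction of the aldehyde or erosion of the E/Z ratio. Fallback: an alkyne route. Setting out from 15, Ohira–Bestmann homologation (dimethyl (1-diazo-2-oxopropyl)phosphonate, K2CO3, MeOH, 0 °C → rt) gives the terminal alkyne F2. Syn-hydrozirconation with Cp2Zr(H)Cl (THF, rt) gives the (E)-alkenylzirconocene chloride F3, which is not isolated and is cleaved with I2 to the (E)-vinyl iodide, so the route is rejoined at 16.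

Further compounds
F0 | step 10 | none | none
F1 | step 16 | 3,19-acetonide, 8-hydroxy-8-[(trimethylsilyl)methyl], (E)-2-iodovinyl on C9 (β-hydroxysilane, hydroxyl axial) | C[Si](C)(C)C[C@@]1(O)CC[C@@H]2[C@]3(C)COC(C)(C)O[C@@H]3CC[C@@]2(C)[C@@H]1/C=C/I
F2 | step 12 | 3,8,19-tris(TBS-oxy) trans-decalin with ethynyl on C9 | CC(C)(C)[Si](C)(C)O[C@@H]1CC[C@@H]2[C@](C)(CO[Si](C)(C)C(C)(C)C)[C@H](O[Si](C)(C)C(C)(C)C)CC[C@@]2(C)[C@@H]1C#C
F3 | step 12 | (E)-alkenylzirconocene chloride from F2 (not isolated) | CC(C)(C)[Si](C)(C)O[C@@H]1CC[C@@H]2[C@](C)(CO[Si](C)(C)C(C)(C)C)[C@H](O[Si](C)(C)C(C)(C)C)CC[C@@]2(C)[C@@H]1/C=C/[Zr](Cl)(C1C=CC=C1)C1C=CC=C1
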